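**Retrosynthetic overview**
1. Sodwanone S (21) ⇐ bis-epoxide 19: ring D (oxepene) is closed last by a diepoxide → cyclic allylic ether cascade (new).
2. 19 ⇐ diene 18 (Shi epoxidation) ⇐ enol triflate 13 + homoprenyl Grignard; the CHMe/quaternary pair of ring C comes from Cu-catalysed conjugate methylation and enolate methylation of enone 10.
3. 10 ⇐ B-alkyl Suzuki coupling of vinyl bicycle 7 with achiral 2-iodocyclohex-2-enone 8 (ring C is bought).
4. 7 ⇐ diol 5 ⇐ acetate-terminated tandem oxa-/carbacyclization of diepoxide 2 (rings A and B in one step, new) ⇐ Shi epoxidation of achiral (E,E)-farnesyl acetate 1 (first stereocentres).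
5. Ring order: A+B (step 2), C (attached in step 5, stereocentres in step 6), D (step 11).

Assumption: the given SMILES defines the target (all eight stereocentres S) and the L-fructose-derived Shi ketone is an available catalyst; G(TES), G(OH) and G(oxo) denote the (5aS,6S,7S,9aS)-7-hydroxy-2,2,5a,7-tetramethyldecahydro-1-benzoxepin-6-yl group carrying (3S)-OSiEt3, (3S)-OH or 3-oxo.

Step 1
Reactants: 1 (2E,6E)-farnesyl acetate
Product: 2 (2E,6S,7S,10S)-6,7:10,11-diepoxy-3,7,11-trimethyldodec-2-en-1-yl acetate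
Conditions: L-fructose-derived Shi ketone (30 mol %), KHSO5 (as 2KHSO5·KHSO4·K2SO4), K2CO3, Bu4NHSO4, MeCN/CH2(OMe)2/aq. Na2B4O7 buffer, 0 °C
Reagents that add atoms: potassium peroxymonosulfate KHSO5, [K+].[O-]S(=O)(=O)OO
Why: Shi asymmetric epoxidation (chiral dioxirane, spiro transition state) oxidises the two electron-rich trisubstituted alkenes with catalyst-controlled face selectivity (this ketone enantiomer gives 6S,7S,10S), while the 2,3-alkene is deactivated by the allylic acetate and survives.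

Step 2
Reactants: 2 diepoxy acetate
Product: 5 (3S,5aS,6R,7S,9aS)-6-(hydroxymethyl)-2,2,5a,7-tetramethyl-3-(triethylsilyloxy)decahydro-1-benzoxepin-7-ol, via acetoxonium triflate 3 (not isolated), via hydroxy acetate 4 (not isolated)
Conditions: Et3SiOTf (1.2 equiv), 2,6-di-tert-butyl-4-methylpyridine, CH2Cl2, −78 °C; aq. NaHCO3; then K2CO3 (cat.), MeOH, 23 °C
Reagents that add atoms: triethylsilyl trifluoromethanesulfonate, CC[Si](CC)(CC)OS(=O)(=O)C(F)(F)F
Why: Proposed new method: silylation of the terminal epoxide lets the neighbouring epoxide oxygen attack its tertiary carbon to give an epoxonium ion, the remaining alkene opens this at the tertiary carbon through a chair (inversion, trans ring fusion, equatorial side chain), and the allylic acetate carbonyl captures the new tertiary cation anti as a trans-fused 1,3-dioxan-2-ylium ion (equatorial C–O, axial methyl) that hydrolysis and methanolysis convert into the diol; the closest known reaction types are the silyl-triflate-triggered tandem oxa-/carbacyclization of 1,5-diepoxides ended by alkenes or enol silanes and acetoxonium capture in acid cyclizations of farnesyl acetate, which have not been combined.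

Step 3
Reactants: 5 TES diol
Product: 6 (3S,5aS,6S,7S,9aS)-7-hydroxy-2,2,5a,7-tetramethyl-3-(triethylsilyloxy)decahydro-1-benzoxepine-6-carbaldehyde
Conditions: TEMPO (10 mol %), PhI(OAc)2, CH2Cl2, 23 °C
Reagents that add atoms: none
Why: Oxoammonium (TEMPO/PhI(OAc)2) oxidation is selective for the primary alcohol and leaves the tertiary alcohol, the silyl ether and the equatorial formyl-bearing stereocentre untouched.

Step 4
Reactants: 6 hydroxy aldehyde
Product: 7 (3S,5aS,6S,7S,9aS)-6-ethenyl-2,2,5a,7-tetramethyl-3-(triethylsilyloxy)decahydro-1-benzoxepin-7-ol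
Conditions: Ph3PCH3Br, KN(SiMe3)2, THF, −78 → 0 °C (aldehyde added to excess ylide)
Reagents that add atoms: methyltriphenylphosphonium bromide, C[P+](c1ccccc1)(c1ccccc1)c1ccccc1.[Br-]
Why: Wittig methylenation is fast on aldehydes at low temperature and the ylide is too weak a base to deprotonate the tertiary alcohol, so retro-aldol cleavage and epimerisation are avoided.

Step 5
Reactants: 7 vinyl bicycle; 8 2-iodocyclohex-2-en-1-one
Product: 10 2-[2-G(TES)-ethyl]cyclohex-2-en-1-one, via B-alkyl-9-BBN 9 (not isolated)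
Conditions: 9-BBN-H (2 equiv), THF, 23 → 50 °C; then 8, PdCl2(dppf) (5 mol %), AsPh3, Cs2CO3, DMF/H2O, 23 °C
Reagents that add atoms: none
Why: Anti-Markovnikov hydroboration of the only alkene followed by B-alkyl Suzuki–Miyaura coupling with the 2-iodoenone forms the two-carbon bridge without touching any stereocentre.

Step 6
Reactants: 10 enone
Product: 12 (2S,3S)-2,3-dimethyl-2-[2-G(TES)-ethyl]cyclohexan-1-one, via magnesium enolate 11 (not isolated)
Conditions: Cu(OTf)2 (5 mol %), chiral imidazolinium salt (NHC precursor, enantiomer giving the 3S adduct, 7 mol %), MeMgBr (3 equiv), Et2O, −30 °C; then MeI, HMPA, −30 → 23 °C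
Reagents that add atoms: methylmagnesium bromide, C[Mg]Br; iodomethane, CI
Why: Copper/NHC-catalysed asymmetric conjugate addition to the α-substituted enone sets the secondary methyl stereocentre under catalyst control, and the regiodefined magnesium enolate is methylated anti to that methyl (enolate alkylation), giving the quaternary centre with the two methyl groups trans.

Step 7
Reactants: 12 ketone
Product: 13 (5S,6S)-5,6-dimethyl-6-[2-G(TES)-ethyl]cyclohex-1-en-1-yl trifluoromethanesulfonate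
Conditions: KN(SiMe3)2 (2.2 equiv), PhNTf2, THF, −78 → 0 °C
Reagents that add atoms: N-phenylbis(trifluoromethanesulfonimide), O=S(=O)(N(c1ccccc1)S(=O)(=O)C(F)(F)F)C(F)(F)F
Why: The ketone has only one enolisable α-position (the other is quaternary), so enolate O-triflation gives a single enol triflate.

Step 8
Reactants: 13 enol triflate; 14 5-bromo-2-methylpent-2-ene
Product: 17 (5S,6S)-5,6-dimethyl-1-(4-methylpent-3-en-1-yl)-6-[2-G(OH)-ethyl]cyclohex-1-ene, via homoprenylmagnesium bromide 15 (not isolated), via TES ether 16 (not isolated)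
Conditions: Mg, THF (Grignard from 14, 3 equiv); 13, Fe(acac)3 (10 mol %), THF/NMP, −30 → 0 °C; then 1 M aq. HCl, THF, 23 °C
Reagents that add atoms: none
Why: Iron-catalysed Kumada-type cross-coupling of alkenyl triflates with alkyl Grignard reagents is fast even at hindered positions, and the acidic work-up cleaves the triethylsilyl ether.

Step 9
Reactants: 17 diol
Product: 18 (5S,6S)-5,6-dimethyl-1-(4-methylpent-3-en-1-yl)-6-[2-G(oxo)-ethyl]cyclohex-1-ene
Conditions: Dess–Martin periodinane, CH2Cl2, 23 °C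
Reagents that add atoms: none
Why: Dess–Martin oxidation converts the only secondary alcohol into the ring A ketone before the second secondary alcohol exists; the tertiary alcohol and the alkenes are inert.

Step 10
Reactants: 18 keto diene
Product: 19 (1R,2S,3S,6S)-1-{2-[(2S)-3,3-dimethyloxiran-2-yl]ethyl}-2,3-dimethyl-2-[2-G(oxo)-ethyl]-7-oxabicyclo[4.1.0]heptane
Conditions: L-fructose-derived Shi ketone (50 mol %), KHSO5 (as 2KHSO5·KHSO4·K2SO4), K2CO3, Bu4NHSO4, MeCN/CH2(OMe)2/aq. Na2B4O7 buffer, 0 °C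
Reagents that add atoms: potassium peroxymonosulfate KHSO5, [K+].[O-]S(=O)(=O)OO
Why: Shi epoxidation gives the (S) side-chain epoxide by catalyst control, and on the ring alkene the catalyst's preferred face is the one anti to the pseudoaxial chain on the quaternary carbon (matched case), which places the epoxide oxygen cis to the quaternary methyl.

Step 11
Reactants: 19 bis-epoxide
Product: 21 sodwanone S, via bis(trimethylsilyl) ether 20 (not isolated)
Conditions: Me3SiOTf (2.5 equiv), 2,6-di-tert-butyl-4-methylpyridine (3 equiv), CH2Cl2, −78 → −40 °C; then K2CO3, MeOH, 0 → 23 °C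
Reagents that add atoms: none
Why: Proposed new method: silylation of the side-chain epoxide lets the ring-epoxide oxygen attack its tertiary carbon (endo mode) to give a bicyclic epoxonium ion whose C–O bond to the fully substituted ring carbon is anti-periplanar to one C–H of the adjacent side-chain methylene, so loss of that proton (the only β-hydrogen apart from the poorly aligned one on the oxygen-bearing carbon) opens it to the seven-membered allylic ether with both C–O stereocentres retained and the alkene geometry fixed by the ring, while the alternative order (ring epoxide to allylic silyl ether first, then 7-endo attack on the second epoxide) leads to the same product; the closest known reaction types are the epoxonium-relay endo oxacyclization of 1,5-diepoxides and the silyl triflate/base isomerisation of epoxides to allylic silyl ethers.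

**Compound list**
1 | (2E,6E)-farnesyl acetate | CC(C)=CCC/C(C)=C/CC/C(C)=C/COC(C)=O | starting material
2 | (2E,6S,7S,10S)-6,7:10,11-diepoxy-3,7,11-trimethyldodec-2-en-1-yl acetate | CC(=O)OC/C=C(\C)CC[C@@H]1O[C@@]1(C)CC[C@@H]1OC1(C)C | intermediate
3 | acetoxonium triflate: 2-methyl-1,3-dioxan-2-ylium ion bridging the C7 oxygen and the CH2 oxygen of 5 (in-flask species) | CC1=[O+]C[C@H]2[C@]3(C)CC[C@H](O[Si](CC)(CC)CC)C(C)(C)O[C@H]3CC[C@]2(C)O1.[O-]S(=O)(=O)C(F)(F)F | intermediate
4 | [(3S,5aS,6R,7S,9aS)-7-hydroxy-2,2,5a,7-tetramethyl-3-(triethylsilyloxy)decahydro-1-benzoxepin-6-yl]methyl acetate (in-flask species) | CC(=O)OC[C@H]1[C@]2(C)CC[C@H](O[Si](CC)(CC)CC)C(C)(C)O[C@H]2CC[C@]1(C)O | intermediate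
5 | (3S,5aS,6R,7S,9aS)-6-(hydroxymethyl)-2,2,5a,7-tetramethyl-3-(triethylsilyloxy)decahydro-1-benzoxepin-7-ol | OC[C@H]1[C@]2(C)CC[C@H](O[Si](CC)(CC)CC)C(C)(C)O[C@H]2CC[C@]1(C)O | intermediate
6 | (3S,5aS,6S,7S,9aS)-7-hydroxy-2,2,5a,7-tetramethyl-3-(triethylsilyloxy)decahydro-1-benzoxepine-6-carbaldehyde | O=C[C@H]1[C@]2(C)CC[C@H](O[Si](CC)(CC)CC)C(C)(C)O[C@H]2CC[C@]1(C)O | intermediate
7 | (3S,5aS,6S,7S,9aS)-6-ethenyl-2,2,5a,7-tetramethyl-3-(triethylsilyloxy)decahydro-1-benzoxepin-7-ol | C=C[C@H]1[C@]2(C)CC[C@H](O[Si](CC)(CC)CC)C(C)(C)O[C@H]2CC[C@]1(C)O | intermediate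
8 | 2-iodocyclohex-2-en-1-one | O=C1CCCC=C1I | starting material
9 | 9-[2-G(TES)-ethyl]-9-borabicyclo[3.3.1]nonane (in-flask species) | B1(C2CCCC1CCC2)CC[C@H]1[C@]2(C)CC[C@H](O[Si](CC)(CC)CC)C(C)(C)O[C@H]2CC[C@]1(C)O | intermediate
10 | 2-[2-G(TES)-ethyl]cyclohex-2-en-1-one | O=C1CCCC=C1CC[C@H]1[C@]2(C)CC[C@H](O[Si](CC)(CC)CC)C(C)(C)O[C@H]2CC[C@]1(C)O | intermediate
11 | bromomagnesium enolate (and alkoxide) of (3S)-3-methyl-2-[2-G(TES)-ethyl]cyclohexanone (in-flask species) | C[C@H]1CCCC(O[Mg]Br)=C1CC[C@H]1[C@]2(C)CC[C@H](O[Si](CC)(CC)CC)C(C)(C)O[C@H]2CC[C@]1(C)O[Mg]Br | intermediate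
12 | (2S,3S)-2,3-dimethyl-2-[2-G(TES)-ethyl]cyclohexan-1-one | C[C@H]1CCCC(=O)[C@@]1(C)CC[C@H]1[C@]2(C)CC[C@H](O[Si](CC)(CC)CC)C(C)(C)O[C@H]2CC[C@]1(C)O | intermediate
13 | (5S,6S)-5,6-dimethyl-6-[2-G(TES)-ethyl]cyclohex-1-en-1-yl trifluoromethanesulfonate | C[C@H]1CCC=C(OS(=O)(=O)C(F)(F)F)[C@@]1(C)CC[C@H]1[C@]2(C)CC[C@H](O[Si](CC)(CC)CC)C(C)(C)O[C@H]2CC[C@]1(C)O | intermediate
14 | 5-bromo-2-methylpent-2-ene | CC(C)=CCCBr | starting material
15 | (4-methylpent-3-en-1-yl)magnesium bromide (in-flask species) | CC(C)=CCC[Mg]Br | intermediate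
16 | (5S,6S)-5,6-dimethyl-1-(4-methylpent-3-en-1-yl)-6-[2-G(TES)-ethyl]cyclohex-1-ene (in-flask species) | C[C@H]1CCC=C(CCC=C(C)C)[C@@]1(C)CC[C@H]1[C@]2(C)CC[C@H](O[Si](CC)(CC)CC)C(C)(C)O[C@H]2CC[C@]1(C)O | intermediate
17 | (5S,6S)-5,6-dimethyl-1-(4-methylpent-3-en-1-yl)-6-[2-G(OH)-ethyl]cyclohex-1-ene | C[C@H]1CCC=C(CCC=C(C)C)[C@@]1(C)CC[C@H]1[C@]2(C)CC[C@H](O)C(C)(C)O[C@H]2CC[C@]1(C)O | intermediate
18 | (5S,6S)-5,6-dimethyl-1-(4-methylpent-3-en-1-yl)-6-[2-G(oxo)-ethyl]cyclohex-1-ene | C[C@H]1CCC=C(CCC=C(C)C)[C@@]1(C)CC[C@H]1[C@]2(C)CCC(=O)C(C)(C)O[C@H]2CC[C@]1(C)O | intermediate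
19 | (1R,2S,3S,6S)-1-{2-[(2S)-3,3-dimethyloxiran-2-yl]ethyl}-2,3-dimethyl-2-[2-G(oxo)-ethyl]-7-oxabicyclo[4.1.0]heptane | C[C@H]1CC[C@@H]2O[C@]2(CC[C@@H]3OC3(C)C)[C@@]1(C)CC[C@H]1[C@]2(C)CCC(=O)C(C)(C)O[C@H]2CC[C@]1(C)O | intermediate
20 | sodwanone S bis(trimethylsilyl) ether (in-flask species) | C[C@H]1CC[C@@H]2OC(C)(C)[C@@H](O[Si](C)(C)C)CC=C2[C@@]1(C)CC[C@H]1[C@]2(C)CCC(=O)C(C)(C)O[C@H]2CC[C@]1(C)O[Si](C)(C)C | intermediate
21 | sodwanone S | C[C@H]1CC[C@@H]2OC(C)(C)[C@@H](O)CC=C2[C@@]1(C)CC[C@H]1[C@]2(C)CCC(=O)C(C)(C)O[C@H]2CC[C@]1(C)O | target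

**Step count and risks**
Total steps: 11. Longest linear sequence: 11 (from 1; compounds 8 and 14 are bought).

The three steps most likely to fail are steps 2, 6 and 11.

Step 2 (new cascade) may fail because the alkene next to the acetate is a weak nucleophile, or because the cation loses a proton instead of being captured. The fallback uses known reaction types only, sets out from 2 and returns at 5. K2CO3/MeOH removes the acetate to give diepoxy alcohol F1, and NaH/BnBr gives benzyl ether F2. Et3SiOTf with 2,6-di-tert-butyl-4-methylpyridine at −78 °C then runs the alkene-terminated tandem oxa-/carbacyclization with proton loss to exocyclic alkene F3 (ring-alkene isomers converge in the next step). Mukaiyama hydration (Mn(dpm)3, PhSiH3, O2, iPrOH) adds the equatorial tertiary hydroxyl to give tertiary alcohol F4, and H2 over Pd/C removes the benzyl group to give 5.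

Step 6 may fail through slow or unselective methyl addition to the hindered 2-alkyl enone, or poor C-methylation of the enolate. The fallback sets the same stereocentre by hydride delivery instead; it sets out from 7 and returns at 12. Borane 9 (from 7) is coupled under the step 5 conditions with iodoenone F5 (2-iodo-3-methylcyclohex-2-en-1-one, made by I2/pyridine α-iodination of 3-methylcyclohex-2-enone) to give enone F6. Asymmetric copper hydride conjugate reduction (Cu(OAc)2, DTBM-SEGPHOS, PhMe2SiH) gives silyl enol ether F7, and MeLi followed by MeI/HMPA methylates anti to the 3-methyl group to give 12.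

Step 11 (new cascade) may fail through hydride or alkyl shift in the epoxonium ion, or elimination of the side-chain epoxide before it is trapped. The fallback uses known chemistry, sets out from 18 and returns at 21. Shi epoxidation with one equivalent of oxidant epoxidises only the unhindered side-chain alkene to give mono-epoxide F8. The singlet-oxygen ene reaction (O2, tetraphenylporphyrin, light, CH2Cl2, −20 °C) on the ring alkene, anti to the pseudoaxial chain and at the less hindered carbon, gives allylic hydroperoxide F9, which PPh3 reduces to allylic alcohol F10. Camphorsulfonic acid (cat., CH2Cl2, 0 °C) then closes ring D by 7-endo opening of the epoxide at its tertiary carbon to give 21.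

**Further compounds**
F1 | step 2 | (2E,6S,7S,10S)-6,7:10,11-diepoxy-3,7,11-trimethyldodec-2-en-1-ol | OC/C=C(\C)CC[C@@H]1O[C@@]1(C)CC[C@@H]1OC1(C)C
F2 | step 2 | benzyl ether of F1 | C(OC/C=C(\C)CC[C@@H]1O[C@@]1(C)CC[C@@H]1OC1(C)C)c1ccccc1
F3 | step 2 | 6-(benzyloxymethyl)-2,2,5a-trimethyl-7-methylidene-3-(triethylsilyloxy)decahydro-1-benzoxepine (ring configuration as in 5) | c1ccccc1COC[C@H]1[C@]2(C)CC[C@H](O[Si](CC)(CC)CC)C(C)(C)O[C@H]2CCC1=C
F4 | step 2 | primary benzyl ether of diol 5 | c1ccccc1COC[C@H]1[C@]2(C)CC[C@H](O[Si](CC)(CC)CC)C(C)(C)O[C@H]2CC[C@]1(C)O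
F5 | step 6 | 2-iodo-3-methylcyclohex-2-en-1-one | CC1=C(I)C(=O)CCC1
F6 | step 6 | 3-methyl-2-[2-G(TES)-ethyl]cyclohex-2-en-1-one | CC1=C(CC[C@H]2[C@]3(C)CC[C@H](O[Si](CC)(CC)CC)C(C)(C)O[C@H]3CC[C@]2(C)O)C(=O)CCC1
F7 | step 6 | dimethylphenylsilyl enol ether of (3S)-3-methyl-2-[2-G(TES)-ethyl]cyclohexanone | C[C@H]1CCCC(O[Si](C)(C)c2ccccc2)=C1CC[C@H]1[C@]2(C)CC[C@H](O[Si](CC)(CC)CC)C(C)(C)O[C@H]2CC[C@]1(C)O
F8 | step 11 | side-chain (S)-mono-epoxide of 18 | C[C@H]1CCC=C(CC[C@@H]2OC2(C)C)[C@@]1(C)CC[C@H]1[C@]2(C)CCC(=O)C(C)(C)O[C@H]2CC[C@]1(C)O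
F9 | step 11 | allylic hydroperoxide: ring C carbinol carbon bears OOH and the exocyclic alkene has the side chain cis to it | C[C@H]1CC[C@H](OO)/C(=C\C[C@@H]2OC2(C)C)[C@@]1(C)CC[C@H]1[C@]2(C)CCC(=O)C(C)(C)O[C@H]2CC[C@]1(C)O
F10 | step 11 | allylic alcohol from F9 | C[C@H]1CC[C@H](O)/C(=C\C[C@@H]2OC2(C)C)[C@@]1(C)CC[C@H]1[C@]2(C)CCC(=O)C(C)(C)O[C@H]2CC[C@]1(C)O
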